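**Retrosynthetic overview**
- The last bond made is the ring B aryl–CH2OH bond: an aryl bromide is coupled with K[AcOCH2BF3], a hydroxymethyl anion (α-oxy carbanion) equivalent, so the carbinol carbon acts as the nucleophile towards the C–Br carbon.
- The aryl bromide is disconnected at the diaryl ether C–O bond into a ring A salicylate phenol and a (2-bromo-4,6-dimethoxyphenyl)(2,4,6-trimethoxyphenyl)iodonium salt (metal-free O-arylation of a doubly ortho-substituted pair).
- The iodonium salt comes from 1-bromo-2-iodo-3,5-dimethoxybenzene, made by iodination of 1-bromo-3,5-dimethoxybenzene; the phenol comes from methyl 2,6-dihydroxy-4-methylbenzoate and prenyl bromide.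
- Ring order: no ring is built. Rings A and B are bought as benzenes, joined through the ether oxygen in step 4, and the last carbon is put on ring B in step 5.

Assumption: the target has no stereocentre and no stereogenic double bond (the prenyl alkene carries two identical methyl groups), so the SMILES defines one achiral compound and no stereocontrol is needed.

**Route**

Step 1
Reactants: 1 1-bromo-3,5-dimethoxybenzene; 2 N-iodosuccinimide
Product: 3 1-bromo-2-iodo-3,5-dimethoxybenzene
Conditions: NIS (1.05 equiv), TFA (10 mol%), MeCN, rt, dark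
Reagents that add atoms: N-iodosuccinimide (2), O=C1CCC(=O)N1I
Why: Electrophilic aromatic iodination, which in 5-substituted 1,3-dimethoxybenzenes goes para to one methoxy group (C2, next to bromine) and not to the position between the two methoxy groups.

Step 2
Reactants: 3 1-bromo-2-iodo-3,5-dimethoxybenzene; 4 p-toluenesulfonic acid monohydrate; 5 1,3,5-trimethoxybenzene
Product: 7 (2-bromo-4,6-dimethoxyphenyl)(2,4,6-trimethoxyphenyl)iodonium tosylate, via hydroxy(tosyloxy)iodoarene 6 (not isolated)
Conditions: mCPBA (1.1 equiv), TsOH·H2O, MeCN, 60 °C, 30 min; then 1,3,5-trimethoxybenzene, 60 °C, 10 min; Et2O precipitation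
Reagents that add atoms: p-toluenesulfonic acid monohydrate (4), Cc1ccc(cc1)S(=O)(=O)O.O; 1,3,5-trimethoxybenzene (5), COc1cc(OC)cc(OC)c1
Why: One-pot unsymmetrical diaryliodonium synthesis, in which mCPBA/TsOH oxidise the aryl iodide to a Koser-type trivalent iodine species (the oxygen from mCPBA leaves as water) that undergoes electrophilic aromatic substitution on the very nucleophilic trimethoxybenzene.

Step 3
Reactants: 8 methyl 2,6-dihydroxy-4-methylbenzoate; 9 1-bromo-3-methylbut-2-ene (prenyl bromide)
Product: 10 methyl 2-hydroxy-4-methyl-6-[(3-methylbut-2-en-1-yl)oxy]benzoate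
Conditions: prenyl bromide (1.0 equiv), K2CO3 (1.1 equiv), acetone, reflux
Reagents that add atoms: 1-bromo-3-methylbut-2-ene (9), CC(C)=CCBr
Why: Williamson ether synthesis on two equivalent phenols, which stops at mono-alkylation because the remaining OH is held in a strong hydrogen bond to the ester carbonyl and only one equivalent of bromide is used.

Step 4
Reactants: 10 methyl 2-hydroxy-4-methyl-6-[(3-methylbut-2-en-1-yl)oxy]benzoate; 7 (2-bromo-4,6-dimethoxyphenyl)(2,4,6-trimethoxyphenyl)iodonium tosylate
Product: 12 methyl 2-(2-bromo-4,6-dimethoxyphenoxy)-4-methyl-6-[(3-methylbut-2-en-1-yl)oxy]benzoate, via aryloxy-diaryl-λ3-iodane 11 (not isolated)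
Conditions: KOt-Bu (1.05 equiv), 7 (1.2 equiv), THF, 0 °C to 40 °C
Reagents that add atoms: (2-bromo-4,6-dimethoxyphenyl)(2,4,6-trimethoxyphenyl)iodonium tosylate (7), COc1cc(Br)c([I+]c2c(OC)cc(OC)cc2OC)c(OC)c1.Cc1ccc(cc1)S([O-])(=O)=O
Why: Metal-free O-arylation with a diaryliodonium salt (ligand exchange, then ligand coupling at trivalent iodine), which tolerates ortho substituents on both partners; the more electron-rich trimethoxyphenyl ligand stays on iodine so the bromo-dimethoxyphenyl group is transferred, and no aryne can form because iodine has no ortho hydrogen.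

Step 5
Reactants: 12 methyl 2-(2-bromo-4,6-dimethoxyphenoxy)-4-methyl-6-[(3-methylbut-2-en-1-yl)oxy]benzoate; 13 potassium (acetoxymethyl)trifluoroborate
Product: 15 methyl 2-[2-(hydroxymethyl)-4,6-dimethoxyphenoxy]-4-methyl-6-[(3-methylbut-2-en-1-yl)oxy]benzoate, via benzylic acetate 14 (not isolated)
Conditions: Pd(dba)2 (5 mol%), RuPhos (10 mol%), 13 (1.5 equiv), K2CO3 (4 equiv), 1,4-dioxane/H2O (10:1), 90 °C
Reagents that add atoms: potassium (acetoxymethyl)trifluoroborate (13), CC(=O)OC[B-](F)(F)F.[K+]
Why: Suzuki–Miyaura coupling of an α-oxy-alkyl trifluoroborate used as a hydroxymethyl anion equivalent, in which zerovalent palladium/RuPhos inserts into the C–Br bond, the carbinol carbon is delivered as a nucleophile and the acetate is saponified in situ; no stereocentre is formed, and the ring A ester survives, whereas an aryllithium at this position would cyclise onto it to give a xanthone.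

**Compound list**
1 | 1-bromo-3,5-dimethoxybenzene | COc1cc(Br)cc(OC)c1 | starting material
2 | N-iodosuccinimide | O=C1CCC(=O)N1I | starting material
3 | 1-bromo-2-iodo-3,5-dimethoxybenzene | COc1cc(Br)c(I)c(OC)c1 | intermediate
4 | p-toluenesulfonic acid monohydrate | Cc1ccc(cc1)S(=O)(=O)O.O | starting material
5 | 1,3,5-trimethoxybenzene | COc1cc(OC)cc(OC)c1 | starting material
6 | 1-bromo-2-[hydroxy(tosyloxy)iodo]-3,5-dimethoxybenzene (not isolated) | COc1cc(Br)c(I(O)OS(=O)(=O)c2ccc(C)cc2)c(OC)c1 | intermediate
7 | (2-bromo-4,6-dimethoxyphenyl)(2,4,6-trimethoxyphenyl)iodonium 4-methylbenzenesulfonate | COc1cc(Br)c([I+]c2c(OC)cc(OC)cc2OC)c(OC)c1.Cc1ccc(cc1)S([O-])(=O)=O | intermediate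
8 | methyl 2,6-dihydroxy-4-methylbenzoate | COC(=O)c1c(O)cc(C)cc1O | starting material
9 | 1-bromo-3-methylbut-2-ene (prenyl bromide) | CC(C)=CCBr | starting material
10 | methyl 2-hydroxy-4-methyl-6-[(3-methylbut-2-en-1-yl)oxy]benzoate | COC(=O)c1c(O)cc(C)cc1OCC=C(C)C | intermediate
11 | methyl 2-{[(2-bromo-4,6-dimethoxyphenyl)(2,4,6-trimethoxyphenyl)-λ3-iodanyl]oxy}-4-methyl-6-[(3-methylbut-2-en-1-yl)oxy]benzoate (not isolated) | COC(=O)c1c(OCC=C(C)C)cc(C)cc1OI(c1c(Br)cc(OC)cc1OC)c1c(OC)cc(OC)cc1OC | intermediate
12 | methyl 2-(2-bromo-4,6-dimethoxyphenoxy)-4-methyl-6-[(3-methylbut-2-en-1-yl)oxy]benzoate | COC(=O)c1c(OCC=C(C)C)cc(C)cc1Oc1c(Br)cc(OC)cc1OC | intermediate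
13 | potassium (acetoxymethyl)trifluoroborate | CC(=O)OC[B-](F)(F)F.[K+] | starting material
14 | methyl 2-[2-(acetoxymethyl)-4,6-dimethoxyphenoxy]-4-methyl-6-[(3-methylbut-2-en-1-yl)oxy]benzoate (not isolated) | COC(=O)c1c(OCC=C(C)C)cc(C)cc1Oc1c(COC(C)=O)cc(OC)cc1OC | intermediate
15 | methyl 2-[2-(hydroxymethyl)-4,6-dimethoxyphenoxy]-4-methyl-6-[(3-methylbut-2-en-1-yl)oxy]benzoate | COC(=O)c1c(OCC=C(C)C)cc(C)cc1Oc1c(CO)cc(OC)cc1OC | target

**Totals**
Total step count: 5.
Longest linear sequence: 4 steps (1 → 3 → 7 → 12 → 15); the ring A branch (8 → 10) is one step.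

**Steps most likely to fail, with fallbacks**

Step 5 is the most exposed. The bromide sits next to a bulky aryloxy group on an electron-rich ring, transmetalation of an α-oxy alkylboron is slow, zerovalent palladium could ionise the prenyl ether, and the new alcohol could lactonise onto the ring A ester. The fallback sets out from 12 and comes back at 15. It swaps the boron reagent for an isocyanide as a formyl anion equivalent that inserts into the aryl–palladium bond. Treatment of 12 with t-BuNC and Et3SiH (Pd(OAc)2, JohnPhos, Na2CO3, DMF, 65 °C) gives methyl 2-{2-[(E)-(tert-butylimino)methyl]-4,6-dimethoxyphenoxy}-4-methyl-6-[(3-methylbut-2-en-1-yl)oxy]benzoate F1. Aqueous acidic work-up hydrolyses it to methyl 2-(2-formyl-4,6-dimethoxyphenoxy)-4-methyl-6-[(3-methylbut-2-en-1-yl)oxy]benzoate F2. NaBH4 in MeOH at 0 °C then reduces the aldehyde, and not the hindered ester, to 15.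

Step 4 may fail because the hydrogen-bonded salicylate phenoxide is a weak nucleophile and the aryl group to be transferred is electron-rich, so some trimethoxyphenyl transfer or slow reaction is possible. The fallback sets out from 3 (with 1 and 10) and comes back at 12. Oxidising 3 with mCPBA/TsOH·H2O in the presence of 1 (CH2Cl2/CF3CH2OH, rt) gives the symmetric bis(2-bromo-4,6-dimethoxyphenyl)iodonium 4-methylbenzenesulfonate F3. Both aryl ligands are then the wanted one, so reaction with 10 and KOt-Bu in THF at 40 °C can only give 12, and the released 3 is recycled.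

Step 2 may fail because the iodide is electron-rich and flanked on both sides, so over-oxidation or self-arylation can compete with clean formation of the trivalent iodine species. The fallback sets out from 3 and 10 and comes back at 12, leaving out hypervalent iodine altogether and making no new compound (F0). It is a copper-catalysed Ullmann ether synthesis (CuI 10 mol%, picolinic acid 20 mol%, K3PO4, DMSO, 90 °C), in which the C–I bond reacts in preference to the C–Br bond.

**Further compounds**
F1 | step 5 | methyl 2-{2-[(E)-(tert-butylimino)methyl]-4,6-dimethoxyphenoxy}-4-methyl-6-[(3-methylbut-2-en-1-yl)oxy]benzoate | COC(=O)c1c(OCC=C(C)C)cc(C)cc1Oc1c(/C=N/C(C)(C)C)cc(OC)cc1OC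
F2 | step 5 | methyl 2-(2-formyl-4,6-dimethoxyphenoxy)-4-methyl-6-[(3-methylbut-2-en-1-yl)oxy]benzoate | COC(=O)c1c(OCC=C(C)C)cc(C)cc1Oc1c(C=O)cc(OC)cc1OC
F3 | step 4 | bis(2-bromo-4,6-dimethoxyphenyl)iodonium 4-methylbenzenesulfonate | COc1cc(Br)c([I+]c2c(Br)cc(OC)cc2OC)c(OC)c1.Cc1ccc(cc1)S([O-])(=O)=O
F0 | step 2 | none | none
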